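**Assumption:** the target is taken as the open γ-hydroxy-enone drawn (its oxygen-bridged lactol is only a ring–chain tautomer), and in the two catalyst-controlled steps (2 and 10) the catalyst antipode that gives the stated configuration is used.

**Locants used below:** C1 = ring carbon bearing methyl and the 4-methylpent-3-enyl chain, C2=C3, C4 (ester carbinol), C5 (tertiary alcohol), C6=C7, C8 (ketone), C9 (hydroxymethyl), C10, C11. The target is (1S,4R,5S) with all three ring alkenes cis.

## Retrosynthetic overview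

1. The 11-membered ring is closed last at C8–C9: a Z-vinyllithium (C9) adds to the carbonyl of a γ,γ-disubstituted butenolide, and lactone opening gives C5–OH, Z-C6=C7 and C8=O at once.
2. The butenolide with the C4/C5 pair comes from a dearomatising vinylogous Mukaiyama aldol of 5-methyl-2-(trimethylsilyloxy)furan (from 2-methylfuran) with an ynal; this forms C4–C5 and both stereocentres in one step.
3. The C4 ester is installed by acylation and Z-C2=C3 by alkyne semihydrogenation.
4. The ynal comes from geraniol: a Cu-catalysed enantioselective SN2' alkynylation sets quaternary C1, and the resulting vinyl group is taken via an aldehyde to the Z-iodoalkenyl unit (C9–C11).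
5. Ring order: the furan/butenolide is a temporary ring; the only ring built is the 11-membered carbocycle, formed as the butenolide opens.

## Route

Step 1
Reactants: 1 geraniol
Product: 2 diethyl (2E)-3,7-dimethylocta-2,6-dien-1-yl phosphate
Conditions: ClP(O)(OEt)2, pyridine, DMAP (cat.), CH2Cl2, 0 °C to rt
Reagents that add atoms: diethyl chlorophosphate, CCOP(=O)(Cl)OCC
Why: O-phosphorylation of the primary allylic alcohol gives the leaving group needed for copper-catalysed SN2' substitution; no stereocentre is involved.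

Step 2
Reactants: 2 diethyl geranyl phosphate; 3 3,3-diethoxyprop-1-yne
Product: 5 (4S)-4-ethenyl-1,1-diethoxy-4,8-dimethylnon-7-en-2-yne, via alkynylalane 4 (not isolated)
Conditions: 3, i-Bu2AlH, Et3N (5 mol %), hexanes, 0 to 22 °C; then 2, CuCl2·2H2O (2 mol %), chiral sulfonate-bridged imidazolinium salt (N-heterocyclic carbene precursor, 2.5 mol %), THF, −30 °C
Reagents that add atoms: none
Why: NHC–copper-catalysed enantioselective allylic substitution with an alkynylaluminium reagent transfers the alkynyl group SN2' to one face of the E-trisubstituted alkene, creating the all-carbon quaternary centre C1 (S) together with the vinyl group; the acetal-bearing alkyne is a new partner for this known reaction class.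

Step 3
Reactants: 5 enyne acetal
Product: 7 (3S)-3-(3,3-diethoxyprop-1-yn-1-yl)-3,7-dimethyloct-6-en-1-ol, via B-alkyl-9-BBN 6 (not isolated)
Conditions: 9-BBN, THF, 0 °C to rt; then NaOH, H2O2, 0 °C
Reagents that add atoms: hydrogen peroxide, OO
Why: Hydroboration–oxidation with 9-BBN is anti-Markovnikov and reacts only with the monosubstituted vinyl group, leaving the trisubstituted alkene and the hindered internal alkyne; C1 is untouched.

Step 4
Reactants: 7 primary alcohol
Product: 8 (3S)-3-(3,3-diethoxyprop-1-yn-1-yl)-3,7-dimethyloct-6-enal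
Conditions: Dess–Martin periodinane, CH2Cl2, 0 °C to rt
Reagents that add atoms: none
Why: Dess–Martin oxidation converts the primary alcohol to the aldehyde (C10) under anhydrous conditions that keep the acetal.

Step 5
Reactants: 8 aldehyde; 9 ethyl (triphenylphosphoranylidene)acetate
Product: 11 ethyl (2Z,5S)-5-(3,3-diethoxyprop-1-yn-1-yl)-2-iodo-5,9-dimethyldeca-2,8-dienoate, via iodo-ylide 10 (not isolated)
Conditions: 9, N-iodosuccinimide, CH2Cl2, −20 °C; then 8, −20 °C to rt
Reagents that add atoms: N-iodosuccinimide, O=C1CCC(=O)N1I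
Why: Wittig olefination with the α-iodo stabilised ylide places the ester trans to the alkyl chain as usual, so iodine is cis to C11 (Z, about 9:1 expected, minor isomer removed by chromatography); this fixes the C9=C10 geometry because iodine is later replaced by C8 with retention.

Step 6
Reactants: 11 iodoenoate
Product: 12 (2Z,5S)-5-(3,3-diethoxyprop-1-yn-1-yl)-2-iodo-5,9-dimethyldeca-2,8-dien-1-ol
Conditions: i-Bu2AlH (2.2 equiv), CH2Cl2, −78 °C; aq. KNa tartrate
Reagents that add atoms: none
Why: 1,2-Reduction of the enoate with i-Bu2AlH at −78 °C gives the allylic alcohol (the future C9 hydroxymethyl) without touching the vinyl iodide, alkyne or acetal.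

Step 7
Reactants: 12 iodo-allylic alcohol
Product: 13 tert-butyl{[(2Z,5S)-5-(3,3-diethoxyprop-1-yn-1-yl)-2-iodo-5,9-dimethyldeca-2,8-dien-1-yl]oxy}diphenylsilane
Conditions: TBDPSCl, imidazole, CH2Cl2, rt
Reagents that add atoms: tert-butyl(chloro)diphenylsilane, CC(C)(C)[Si](Cl)(c1ccccc1)c1ccccc1
Why: Silylation of the primary alcohol with a TBDPS group, chosen because it survives the acidic acetal cleavage, the later trimethylsilyl ether hydrolysis and t-BuLi.

Step 8
Reactants: 13 silyl ether acetal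
Product: 14 (4S,6Z)-8-{[tert-butyl(diphenyl)silyl]oxy}-7-iodo-4-methyl-4-(4-methylpent-3-en-1-yl)oct-6-en-2-ynal
Conditions: Amberlyst-15, acetone/H2O (20:1), rt
Reagents that add atoms: water, O
Why: Acid-catalysed acetal hydrolysis on a sulfonic acid resin in wet acetone unmasks the ynal (C4 aldehyde) while the TBDPS ether, vinyl iodide and trisubstituted alkene remain.

Step 9
Reactants: 15 2-methylfuran
Product: 17 trimethyl[(5-methylfuran-2-yl)oxy]silane, via furyllithium 16 (not isolated)
Conditions: n-BuLi, THF, −20 to 0 °C; then Me3SiOOSiMe3, −78 to 0 °C; distillation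
Reagents that add atoms: bis(trimethylsilyl) peroxide, C[Si](C)(C)OO[Si](C)(C)C
Why: α-Lithiation of the furan followed by electrophilic oxygenation of the furyllithium with the silyl peroxide (O–O cleavage with silyl transfer) gives the aromatic 2-silyloxyfuran, a dienolate equivalent of the γ-methylbutenolide.

Step 10
Reactants: 14 ynal; 17 5-methyl-2-(trimethylsilyloxy)furan
Product: 19 (5S)-5-[(1R,4S,6Z)-8-{[tert-butyl(diphenyl)silyl]oxy}-1-hydroxy-7-iodo-4-methyl-4-(4-methylpent-3-en-1-yl)oct-6-en-2-yn-1-yl]-5-methylfuran-2(5H)-one, via silyl ether 18 (not isolated)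
Conditions: 17 (1.5 equiv), cinchona-alkaloid 9-thiourea ammonium carboxylate (chiral ion-pair catalyst, 10 mol %, pseudoenantiomer giving 1R,5S), CH2Cl2/Et2O, −40 °C; then 1 M HCl, THF, 0 °C
Reagents that add atoms: none
Why: Proposed new method: the carboxylate desilylates 17 to an ammonium-paired 5-methylfuranolate that attacks the thiourea-bound ynal through its methyl-bearing γ-carbon, breaking furan aromaticity and forming C4–C5 in an open transition state with the aldehyde oxygen anti to the ring oxygen and the slim alkynyl group next to it, which gives C4–O anti to C5–O along C3–C4–C5–C6 (C4 R, quaternary C5 S) with the face chosen by the catalyst; the closest known reaction type is the enantioselective vinylogous Mukaiyama aldol of 2-silyloxyfurans under chiral ammonium carboxylate or fluoride activation, which gives this erythro-type series, and a 5-methyl donor with an ynal acceptor is the untested extension.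

Step 11
Reactants: 19 aldol adduct; 20 3-methylbut-2-enoyl chloride
Product: 21 (1R,4S,6Z)-8-{[tert-butyl(diphenyl)silyl]oxy}-7-iodo-4-methyl-1-[(2S)-2-methyl-5-oxo-2,5-dihydrofuran-2-yl]-4-(4-methylpent-3-en-1-yl)oct-6-en-2-yn-1-yl 3-methylbut-2-enoate
Conditions: 20, pyridine, DMAP (10 mol %), CH2Cl2, 0 °C
Reagents that add atoms: none
Why: DMAP-catalysed acylation of the secondary propargylic alcohol proceeds with retention at C4, pyridine (not a trialkylamine) avoiding ketene formation and deconjugation of the acyl chloride; the ester also blocks retro-aldol cleavage.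

Step 12
Reactants: 21 alkynyl ester
Product: 22 (1R,2Z,4S,6Z)-8-{[tert-butyl(diphenyl)silyl]oxy}-7-iodo-4-methyl-1-[(2S)-2-methyl-5-oxo-2,5-dihydrofuran-2-yl]-4-(4-methylpent-3-en-1-yl)octa-2,6-dien-1-yl 3-methylbut-2-enoate
Conditions: H2 (1 atm), Pd/CaCO3 poisoned with Pb(OAc)2 (Lindlar), quinoline, EtOAc, 0 °C, stopped at 1 equiv H2
Reagents that add atoms: none
Why: Lindlar semihydrogenation adds H2 syn to the alkyne to give the Z C2=C3 alkene, the poisoned catalyst and quinoline sparing the other alkenes, the butenolide and the hindered vinyl iodide.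

Step 13
Reactants: 22 Z,Z-dienyl iodide butenolide
Product: 25 (1R,2Z,4S,6Z,9Z,11S)-7-({[tert-butyl(diphenyl)silyl]oxy}methyl)-11-hydroxy-4,11-dimethyl-4-(4-methylpent-3-en-1-yl)-8-oxocycloundeca-2,6,9-trien-1-yl 3-methylbut-2-enoate, via vinyllithium 23 (not isolated), via bridged lithium lactolate 24 (not isolated)
Conditions: t-BuLi (2.1 equiv), THF/Et2O/pentane (4:1:1), 1 mM, −100 to −78 °C; AcOH quench at −78 °C
Reagents that add atoms: none
Why: Iodine–lithium exchange, faster than carbonyl addition at −100 °C, gives a configurationally stable vinyllithium that acylates intramolecularly on the strained butenolide carbonyl in preference to the hindered β,β-disubstituted enoate (Parham-type cyclisation, pre-organised by the two Z alkenes and the quaternary carbon); the bridged lactolate cannot over-add and opens on protonation to the Z γ-hydroxy-enone, so the 11-membered ring, C5–OH, Z C6=C7 and C8=O all appear in this step.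

Step 14
Reactants: 25 silyl-protected macrocycle
Product: 26 target, (1R,2Z,4S,6Z,9Z,11S)-11-hydroxy-7-(hydroxymethyl)-4,11-dimethyl-4-(4-methylpent-3-en-1-yl)-8-oxocycloundeca-2,6,9-trien-1-yl 3-methylbut-2-enoate (CNP0230506.4)
Conditions: HF·pyridine, pyridine, THF, 0 °C to rt
Reagents that add atoms: none
Why: Fluoride desilylation under buffered, non-basic conditions frees the primary allylic alcohol without acyl migration to the neighbouring tertiary alcohol or isomerisation of the cis-enone.

## Compound list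

1 | geraniol, (2E)-3,7-dimethylocta-2,6-dien-1-ol | CC(C)=CCC/C(C)=C/CO | starting material
2 | diethyl (2E)-3,7-dimethylocta-2,6-dien-1-yl phosphate | CC(C)=CCC/C(C)=C/COP(=O)(OCC)OCC | intermediate
3 | 3,3-diethoxyprop-1-yne | C#CC(OCC)OCC | starting material
4 | (3,3-diethoxyprop-1-yn-1-yl)bis(2-methylpropyl)alumane | CCOC(OCC)C#C[Al](CC(C)C)CC(C)C | intermediate
5 | (4S)-4-ethenyl-1,1-diethoxy-4,8-dimethylnon-7-en-2-yne | CC(C)=CCC[C@](C=C)(C)C#CC(OCC)OCC | intermediate
6 | 9-[(3R)-3-(3,3-diethoxyprop-1-yn-1-yl)-3,7-dimethyloct-6-en-1-yl]-9-borabicyclo[3.3.1]nonane | CC(C)=CCC[C@](CCB1C2CCCC1CCC2)(C)C#CC(OCC)OCC | intermediate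
7 | (3S)-3-(3,3-diethoxyprop-1-yn-1-yl)-3,7-dimethyloct-6-en-1-ol | CC(C)=CCC[C@](CCO)(C)C#CC(OCC)OCC | intermediate
8 | (3S)-3-(3,3-diethoxyprop-1-yn-1-yl)-3,7-dimethyloct-6-enal | CC(C)=CCC[C@](CC=O)(C)C#CC(OCC)OCC | intermediate
9 | ethyl (triphenylphosphoranylidene)acetate | CCOC(=O)C=P(c1ccccc1)(c1ccccc1)c1ccccc1 | starting material
10 | ethyl iodo(triphenylphosphoranylidene)acetate | CCOC(=O)C(I)=P(c1ccccc1)(c1ccccc1)c1ccccc1 | intermediate
11 | ethyl (2Z,5S)-5-(3,3-diethoxyprop-1-yn-1-yl)-2-iodo-5,9-dimethyldeca-2,8-dienoate | CC(C)=CCC[C@](C/C=C(\I)C(=O)OCC)(C)C#CC(OCC)OCC | intermediate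
12 | (2Z,5S)-5-(3,3-diethoxyprop-1-yn-1-yl)-2-iodo-5,9-dimethyldeca-2,8-dien-1-ol | CC(C)=CCC[C@](C/C=C(\I)CO)(C)C#CC(OCC)OCC | intermediate
13 | tert-butyl{[(2Z,5S)-5-(3,3-diethoxyprop-1-yn-1-yl)-2-iodo-5,9-dimethyldeca-2,8-dien-1-yl]oxy}diphenylsilane | CC(C)=CCC[C@](C/C=C(\I)CO[Si](c1ccccc1)(c1ccccc1)C(C)(C)C)(C)C#CC(OCC)OCC | intermediate
14 | (4S,6Z)-8-{[tert-butyl(diphenyl)silyl]oxy}-7-iodo-4-methyl-4-(4-methylpent-3-en-1-yl)oct-6-en-2-ynal | CC(C)=CCC[C@](C/C=C(\I)CO[Si](c1ccccc1)(c1ccccc1)C(C)(C)C)(C)C#CC=O | intermediate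
15 | 2-methylfuran | Cc1ccco1 | starting material
16 | (5-methylfuran-2-yl)lithium | Cc1ccc([Li])o1 | intermediate
17 | trimethyl[(5-methylfuran-2-yl)oxy]silane | Cc1ccc(O[Si](C)(C)C)o1 | intermediate
18 | trimethylsilyl ether of 19 (O-silylated at the carbinol, 1R,5S) | CC(C)=CCC[C@](C/C=C(\I)CO[Si](c1ccccc1)(c1ccccc1)C(C)(C)C)(C)C#C[C@@H](O[Si](C)(C)C)[C@@]1(C)OC(=O)C=C1 | intermediate
19 | (5S)-5-[(1R,4S,6Z)-8-{[tert-butyl(diphenyl)silyl]oxy}-1-hydroxy-7-iodo-4-methyl-4-(4-methylpent-3-en-1-yl)oct-6-en-2-yn-1-yl]-5-methylfuran-2(5H)-one | CC(C)=CCC[C@](C/C=C(\I)CO[Si](c1ccccc1)(c1ccccc1)C(C)(C)C)(C)C#C[C@@H](O)[C@@]1(C)OC(=O)C=C1 | intermediate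
20 | 3-methylbut-2-enoyl chloride | CC(C)=CC(=O)Cl | starting material
21 | (1R,4S,6Z)-8-{[tert-butyl(diphenyl)silyl]oxy}-7-iodo-4-methyl-1-[(2S)-2-methyl-5-oxo-2,5-dihydrofuran-2-yl]-4-(4-methylpent-3-en-1-yl)oct-6-en-2-yn-1-yl 3-methylbut-2-enoate | CC(C)=CCC[C@](C/C=C(\I)CO[Si](c1ccccc1)(c1ccccc1)C(C)(C)C)(C)C#C[C@@H](OC(=O)C=C(C)C)[C@@]1(C)OC(=O)C=C1 | intermediate
22 | (1R,2Z,4S,6Z)-8-{[tert-butyl(diphenyl)silyl]oxy}-7-iodo-4-methyl-1-[(2S)-2-methyl-5-oxo-2,5-dihydrofuran-2-yl]-4-(4-methylpent-3-en-1-yl)octa-2,6-dien-1-yl 3-methylbut-2-enoate | CC(C)=CCC[C@](C/C=C(\I)CO[Si](c1ccccc1)(c1ccccc1)C(C)(C)C)(C)/C=C\[C@@H](OC(=O)C=C(C)C)[C@@]1(C)OC(=O)C=C1 | intermediate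
23 | vinyllithium from 22 (Li in place of I, Z geometry kept) | CC(C)=CCC[C@](C/C=C(\[Li])CO[Si](c1ccccc1)(c1ccccc1)C(C)(C)C)(C)/C=C\[C@@H](OC(=O)C=C(C)C)[C@@]1(C)OC(=O)C=C1 | intermediate
24 | bridged lithium lactolate (lithium salt of the C8 hemiketal; the former lactone oxygen bridges C5 and C8 of the new 11-membered ring, C8 configuration fixed by the bridge) | CC(C)=CCC[C@]1(C)/C=C\[C@@H](OC(=O)C=C(C)C)[C@@]2(C)O[C@](O[Li])(C=C2)/C(CO[Si](c3ccccc3)(c3ccccc3)C(C)(C)C)=C\C1 | intermediate
25 | (1R,2Z,4S,6Z,9Z,11S)-7-({[tert-butyl(diphenyl)silyl]oxy}methyl)-11-hydroxy-4,11-dimethyl-4-(4-methylpent-3-en-1-yl)-8-oxocycloundeca-2,6,9-trien-1-yl 3-methylbut-2-enoate | CC(C)=CCC[C@]1(C)/C=C\[C@@H](OC(=O)C=C(C)C)[C@@](C)(O)/C=C\C(=O)/C(CO[Si](c2ccccc2)(c2ccccc2)C(C)(C)C)=C\C1 | intermediate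
26 | (1R,2Z,4S,6Z,9Z,11S)-11-hydroxy-7-(hydroxymethyl)-4,11-dimethyl-4-(4-methylpent-3-en-1-yl)-8-oxocycloundeca-2,6,9-trien-1-yl 3-methylbut-2-enoate | CC(C)=CCC[C@]1(C)/C=C\[C@@H](OC(=O)C=C(C)C)[C@@](C)(O)/C=C\C(=O)/C(CO)=C\C1 | target

## Step count and risks

Total step count: 14. Longest linear sequence: 13 (steps 1–8 and 10–14 from geraniol); step 9 is a one-step side branch.

**Most likely to fail, first: step 10.** Attack through the hindered methyl-bearing γ-carbon, the C4/C5 relative configuration and the catalyst face selection are all unproven for this donor–acceptor pair. The fallback sets out from 14 (with 17) and comes back at 21. The two are combined under Lewis-acid catalysis (Ti(OiPr)4/BINOL, Et2O, −20 °C), the mode that gives the opposite, threo-type relative configuration with 2-silyloxyfurans, with the BINOL antipode chosen for 5S. The first-formed trimethylsilyl ether of the (1S)-epimer F1 is hydrolysed on acidic work-up to the (1S,5S) carbinol epimer F2. F2 is then esterified with 3-methylbut-2-enoic acid under Mitsunobu conditions (PPh3, DIAD, toluene, 0 °C), which inverts the propargylic carbinol and installs the ester in one operation to give 21.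

**Second: step 13.** Closing an 11-membered ring with an organolithium while a second ester is present may give acyl transfer, enolisation or oligomers. The fallback sets out from 19 and comes back at 25, closing the ring on an aldehyde with an organochromium reagent before the ester exists:
- 19 is silylated (TESCl, imidazole) to the triethylsilyl ether F3.
- F3 is semihydrogenated as in step 12 to the Z-alkene F4.
- The butenolide of F4 is reduced (i-Bu2AlH, CH2Cl2, −78 °C) to the lactol F5, which is in equilibrium with its cis-hydroxy-enal.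
- Nozaki–Hiyama–Kishi ring closure (CrCl2, NiCl2 cat., DMSO/THF, 2 mM, rt) gives the macrocyclic C5,C8-diol F6 as a C8 epimer mixture.
- MnO2 oxidises the doubly allylic C8 alcohol to the dienone F7.
- AcOH/THF/H2O removes only the triethylsilyl group to give the C4 alcohol F8.
- Acylation of F8 with 20 (pyridine, DMAP) gives 25.

**Third: step 12.** The catalyst may also cleave the vinyl iodide or reduce past the alkene. The fallback sets out from 21 and comes back at 22 without any transition metal: hydroboration with dicyclohexylborane (THF, 0 °C), which adds syn with boron at C3 (away from the quaternary carbon), gives the alkenylborane F9, and protonolysis with acetic acid at rt replaces boron by hydrogen with retention to give 22.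

## Further compounds

F1 | step 10 | trimethylsilyl ether of the (1S)-epimer of 19 (1S,5S) | CC(C)=CCC[C@](C/C=C(\I)CO[Si](c1ccccc1)(c1ccccc1)C(C)(C)C)(C)C#C[C@H](O[Si](C)(C)C)[C@@]1(C)OC(=O)C=C1
F2 | step 10 | (5S)-5-[(1S,4S,6Z)-8-{[tert-butyl(diphenyl)silyl]oxy}-1-hydroxy-7-iodo-4-methyl-4-(4-methylpent-3-en-1-yl)oct-6-en-2-yn-1-yl]-5-methylfuran-2(5H)-one | CC(C)=CCC[C@](C/C=C(\I)CO[Si](c1ccccc1)(c1ccccc1)C(C)(C)C)(C)C#C[C@H](O)[C@@]1(C)OC(=O)C=C1
F3 | step 13 | triethylsilyl ether of 19 | CC(C)=CCC[C@](C/C=C(\I)CO[Si](c1ccccc1)(c1ccccc1)C(C)(C)C)(C)C#C[C@@H](O[Si](CC)(CC)CC)[C@@]1(C)OC(=O)C=C1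
F4 | step 13 | (2Z)-alkene from F3 (C4 triethylsilyl ether, butenolide intact) | CC(C)=CCC[C@](C/C=C(\I)CO[Si](c1ccccc1)(c1ccccc1)C(C)(C)C)(C)/C=C\[C@@H](O[Si](CC)(CC)CC)[C@@]1(C)OC(=O)C=C1
F5 | step 13 | lactol from F4 (5-hydroxy-2,5-dihydrofuran, anomer mixture) | CC(C)=CCC[C@](C/C=C(\I)CO[Si](c1ccccc1)(c1ccccc1)C(C)(C)C)(C)/C=C\[C@@H](O[Si](CC)(CC)CC)[C@@]1(C)OC(O)C=C1
F6 | step 13 | macrocyclic C5,C8-diol (C4 triethylsilyl ether, primary TBDPS ether, C8 epimer mixture) | CC(C)=CCC[C@]1(C)/C=C\[C@@H](O[Si](CC)(CC)CC)[C@@](C)(O)/C=C\C(O)/C(CO[Si](c2ccccc2)(c2ccccc2)C(C)(C)C)=C\C1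
F7 | step 13 | macrocyclic dienone with C4 triethylsilyl ether and primary TBDPS ether | CC(C)=CCC[C@]1(C)/C=C\[C@@H](O[Si](CC)(CC)CC)[C@@](C)(O)/C=C\C(=O)/C(CO[Si](c2ccccc2)(c2ccccc2)C(C)(C)C)=C\C1
F8 | step 13 | macrocyclic dienone with free C4 and C5 hydroxyls and primary TBDPS ether | CC(C)=CCC[C@]1(C)/C=C\[C@@H](O)[C@@](C)(O)/C=C\C(=O)/C(CO[Si](c2ccccc2)(c2ccccc2)C(C)(C)C)=C\C1
F9 | step 12 | C3-(dicyclohexylboryl) alkene from 21 (syn H–B adduct) | CC(C)=CCC[C@](C/C=C(\I)CO[Si](c1ccccc1)(c1ccccc1)C(C)(C)C)(C)/C=C(/B(C1CCCCC1)C1CCCCC1)[C@@H](OC(=O)C=C(C)C)[C@@]1(C)OC(=O)C=C1
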